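The lower (epigallocatechin) pyran ring C is disconnected at C4–C4a. Catechin C4 is first joined to a phloroglucinol-derived phenol, whose oxygen is then alkylated with an enantiopure epoxy alcohol carrying ring B; the precursor is thus an aryl 1-aryl-2,3-epoxypropyl ether with both stereocentres in place. A gold-catalysed 6-endo epoxide–arene Friedel–Crafts alkylation then closes ring C through the nucleophilic ring A carbon ortho to O1. Because the other ortho carbon (C8) already bears the catechin unit, closure is regiospecific and fixes the 4→8 linkage, and the C2/C3 cis relationship is delivered untouched from Sharpless epoxidation and Mitsunobu inversion. Galloylation and hydrogenolysis finish.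

Key step: step 7

Remark: the target is read as (+)-catechin-(4α→8)-(−)-epigallocatechin 3-O-gallate (upper unit 2R,3S with the C4 aryl bond trans to O3, lower unit 2R,3R); flavan locants are used for each unit, and 4, 6 and 11 are taken as purchasable.

Step 1
Reactants: 1 (+)-catechin
Product: 2 3,5,7,3',4'-penta-O-benzyl-(+)-catechin (2R,3S)
Conditions: NaH (6 equiv), BnBr (6 equiv), DMF, 0 °C → rt
Reagents that add atoms: benzyl bromide BrCc1ccccc1
Why: Williamson etherification of the four phenoxides and the C3 alkoxide touches no stereocentre, and the O3 benzyl ether keeps the upper 3-oxygen distinct from the lower one until the final hydrogenolysis.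

Step 2
Reactants: 2 penta-O-benzyl-(+)-catechin
Product: 3 (2R,3S,4S)-3,5,7-tris(benzyloxy)-2-[3,4-bis(benzyloxy)phenyl]-4-(2-ethoxyethoxy)chromane (4β ether, 3,4-cis)
Conditions: DDQ (2 equiv), EtOCH2CH2OH (5 equiv), CH2Cl2, rt
Reagents that add atoms: 2-ethoxyethanol CCOCCO
Why: DDQ benzylic oxidation abstracts hydride from C4 (the cation is stabilised by O1, O5 and O7 of ring A) and the alcohol traps it, expected mainly as the axial 4β ether; this centre is erased in step 3.

Step 3
Reactants: 3 4β-(2-ethoxyethoxy) ether; 4 3,5-bis(benzyloxy)phenol (3 equiv)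
Product: 5 3,5-bis(benzyloxy)-2-(penta-O-benzylcatechin-4α-yl)phenol (upper unit 2,3-trans-3,4-trans)
Conditions: TMSOTf (0.2 equiv), CH2Cl2, −78 → −40 °C; Et3N quench
Reagents that add atoms: none
Why: TMSOTf ionises the C4 ether to the ring A-stabilised cation, which undergoes Friedel–Crafts arylation at one of the two equivalent carbons ortho to the free hydroxyl of 4 (less hindered than the carbon between the two benzyloxy groups, and the site taken by cinnamyl cations with this phenol), from the face anti to the 3-benzyloxy group, so substrate control sets C4 as 4α (3,4-trans).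

Step 4
Reactants: 6 3,4,5-tris(benzyloxy)benzaldehyde
Product: 7 rac-1-[3,4,5-tris(benzyloxy)phenyl]prop-2-en-1-ol
Conditions: CH2=CHMgBr, THF, 0 °C; aq. NH4Cl
Reagents that add atoms: vinylmagnesium bromide C=C[Mg]Br
Why: Grignard 1,2-addition to the aldehyde gives the racemic secondary allylic alcohol, which is resolved in step 5.

Step 5
Reactants: 7 racemic allylic alcohol
Product: 8 (S)-[(2R)-oxiran-2-yl][3,4,5-tris(benzyloxy)phenyl]methanol (erythro)
Conditions: Ti(OiPr)4 (10 mol %), L-(+)-DIPT (15 mol %), t-BuOOH (0.5 equiv), 4 Å MS, CH2Cl2, −20 °C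
Reagents that add atoms: tert-butyl hydroperoxide CC(C)(C)OO
Why: Sharpless asymmetric epoxidation run as a kinetic resolution: with L-(+)-DIPT the (R)-alcohol should be epoxidised fast on the vinyl face dictated by the tartrate, which sets the oxirane carbon (R) under catalyst control and gives the erythro epoxy alcohol, while the (S)-alcohol is left behind.

Step 6
Reactants: 5 phenol; 8 epoxy alcohol (1.5 equiv)
Product: 9 1-{(R)-[(2R)-oxiran-2-yl][3,4,5-tris(benzyloxy)phenyl]methoxy}-3,5-bis(benzyloxy)-2-(penta-O-benzylcatechin-4α-yl)benzene (threo ether)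
Conditions: PPh3, DIAD, toluene, 0 °C → rt, high concentration
Reagents that add atoms: none
Why: Mitsunobu etherification: the phenol displaces the benzylic oxyphosphonium by SN2 with inversion (S → R), turning the erythro alcohol into the threo aryl ether that maps onto the 2,3-cis relationship, and the epoxide is inert to the neutral conditions.

Step 7
Reactants: 9 threo epoxy aryl ether
Product: 10 3,5,7,3',4'-penta-O-benzylcatechin-(4α→8)-5,7,3',4',5'-penta-O-benzyl-(−)-epigallocatechin (lower unit 2R,3R, free 3-OH)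
Conditions: AuCl3 (5 mol %), AgOSO2CF3 (15 mol %), ClCH2CH2Cl, 0 °C → rt
Reagents that add atoms: none
Why: AuCl3 with AgOSO2CF3 gives a cationic trivalent gold Lewis acid that coordinates the oxirane oxygen; ring A carbon C4a attacks the terminal oxirane carbon C4 in an SN2-like Friedel–Crafts alkylation, and rearomatisation with proton transfer releases the C3 hydroxyl and the catalyst. The closest known reaction type is the gold-catalysed intramolecular epoxide–arene cycloalkylation of aryl glycidyl ethers to chroman-3-ols, including 2-aryl examples. Ring C closes in the 6-endo-tet mode (both oxirane carbons end up in the ring); the 5-exo alternative would need attack at the more hindered internal carbon. No stereocentre is created: C2 (R) and C3 (R) are carried over from 9 because neither the C2–O1 nor the C3–O bond is touched, so the threo ether gives the 2,3-cis flavan-3-ol. The step needs site selectivity on ring A and chemoselectivity for epoxide activation over ionisation of the benzylic C2–O1 ether. The first is secured because C4a is the only free carbon ortho to O1 (C8 carries the catechin unit, so a 4→6 isomer cannot form); the second rests on the mild oxophilic catalyst and on the poor cation stabilisation by a 3,4,5-tris(benzyloxy)phenyl group next to an electron-withdrawing oxirane.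

Step 8
Reactants: 10 cis-flavan-3-ol; 11 3,4,5-tris(benzyloxy)benzoic acid
Product: 12 3-O-[3,4,5-tris(benzyloxy)benzoyl] ester of 10 (tridecabenzyl ether of the target)
Conditions: DCC, DMAP (cat.), CH2Cl2, rt
Reagents that add atoms: none
Why: Steglich esterification acylates the only free hydroxyl, the axial C3–OH of the lower unit (the upper C3 oxygen is benzylated), without touching any stereocentre.

Step 9
Reactants: 12 perbenzylated gallate
Product: 13 (+)-catechin-(4α→8)-(−)-epigallocatechin 3-O-gallate (target)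
Conditions: H2 (1 atm), Pd(OH)2/C, THF/MeOH, rt
Reagents that add atoms: none
Why: Hydrogenolysis cleaves all thirteen benzyl ethers in one operation, while the gallate ester, the interflavan C4–C8 bond and the cyclic C2–O1 ethers are expected to survive the neutral conditions used for benzylated proanthocyanidin gallates.

Compound list
1 | (+)-catechin, (2R,3S)-2-(3,4-dihydroxyphenyl)chromane-3,5,7-triol | O[C@H]1Cc2c(O)cc(O)cc2O[C@@H]1c1ccc(O)c(O)c1 | starting material
2 | 3,5,7,3',4'-penta-O-benzyl-(+)-catechin (2R,3S) | O(Cc1ccccc1)[C@H]1Cc2c(OCc3ccccc3)cc(OCc3ccccc3)cc2O[C@@H]1c1ccc(OCc2ccccc2)c(OCc2ccccc2)c1 | intermediate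
3 | (2R,3S,4S)-3,5,7-tris(benzyloxy)-2-[3,4-bis(benzyloxy)phenyl]-4-(2-ethoxyethoxy)chromane | CCOCCO[C@H]1c2c(OCc3ccccc3)cc(OCc3ccccc3)cc2O[C@H](c2ccc(OCc3ccccc3)c(OCc3ccccc3)c2)[C@H]1OCc1ccccc1 | intermediate
4 | 3,5-bis(benzyloxy)phenol | Oc1cc(OCc2ccccc2)cc(OCc2ccccc2)c1 | starting material
5 | 3,5-bis(benzyloxy)-2-(penta-O-benzylcatechin-4α-yl)phenol (upper unit 2R,3S, 3,4-trans) | Oc1cc(OCc2ccccc2)cc(OCc2ccccc2)c1[C@@H]1c2c(OCc3ccccc3)cc(OCc3ccccc3)cc2O[C@H](c2ccc(OCc3ccccc3)c(OCc3ccccc3)c2)[C@H]1OCc1ccccc1 | intermediate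
6 | 3,4,5-tris(benzyloxy)benzaldehyde | O=Cc1cc(OCc2ccccc2)c(OCc2ccccc2)c(OCc2ccccc2)c1 | starting material
7 | rac-1-[3,4,5-tris(benzyloxy)phenyl]prop-2-en-1-ol | C=CC(O)c1cc(OCc2ccccc2)c(OCc2ccccc2)c(OCc2ccccc2)c1 | intermediate
8 | (S)-[(2R)-oxiran-2-yl][3,4,5-tris(benzyloxy)phenyl]methanol (erythro) | O[C@H]([C@H]1CO1)c1cc(OCc2ccccc2)c(OCc2ccccc2)c(OCc2ccccc2)c1 | intermediate
9 | threo aryl ether of 5 with 8, (R) at the benzylic ether carbon and (R) at the oxirane carbon | O(c1cc(OCc2ccccc2)cc(OCc2ccccc2)c1[C@@H]1c2c(OCc3ccccc3)cc(OCc3ccccc3)cc2O[C@H](c2ccc(OCc3ccccc3)c(OCc3ccccc3)c2)[C@H]1OCc1ccccc1)[C@@H]([C@H]1CO1)c1cc(OCc2ccccc2)c(OCc2ccccc2)c(OCc2ccccc2)c1 | intermediate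
10 | penta-O-benzylcatechin-(4α→8)-5,7,3',4',5'-penta-O-benzyl-(−)-epigallocatechin (lower unit 2R,3R) | O[C@@H]1Cc2c(OCc3ccccc3)cc(OCc3ccccc3)c([C@@H]3c4c(OCc5ccccc5)cc(OCc5ccccc5)cc4O[C@H](c4ccc(OCc5ccccc5)c(OCc5ccccc5)c4)[C@H]3OCc3ccccc3)c2O[C@@H]1c1cc(OCc2ccccc2)c(OCc2ccccc2)c(OCc2ccccc2)c1 | intermediate
11 | 3,4,5-tris(benzyloxy)benzoic acid | O=C(O)c1cc(OCc2ccccc2)c(OCc2ccccc2)c(OCc2ccccc2)c1 | starting material
12 | 3-O-[3,4,5-tris(benzyloxy)benzoyl] ester of 10 | O=C(O[C@@H]1Cc2c(OCc3ccccc3)cc(OCc3ccccc3)c([C@@H]3c4c(OCc5ccccc5)cc(OCc5ccccc5)cc4O[C@H](c4ccc(OCc5ccccc5)c(OCc5ccccc5)c4)[C@H]3OCc3ccccc3)c2O[C@@H]1c1cc(OCc2ccccc2)c(OCc2ccccc2)c(OCc2ccccc2)c1)c1cc(OCc2ccccc2)c(OCc2ccccc2)c(OCc2ccccc2)c1 | intermediate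
13 | (+)-catechin-(4α→8)-(−)-epigallocatechin 3-O-gallate | O=C(O[C@@H]1Cc2c(O)cc(O)c([C@@H]3c4c(O)cc(O)cc4O[C@H](c4ccc(O)c(O)c4)[C@H]3O)c2O[C@@H]1c1cc(O)c(O)c(O)c1)c1cc(O)c(O)c(O)c1 | target

Total step count: 9. Longest linear sequence: 7 steps (steps 1, 2, 3, 6, 7, 8, 9 from 1).

Steps most likely to fail

Step 7 (ring closure). Ionisation of the benzylic C2–O1 ether, which would scramble C2, or a hydride shift of the activated oxirane to an aldehyde may outrun arene attack. The fallback sets out from 5 and 7 and returns at 10; it closes ring C at O1–C2 instead. Phenol 5 is alkylated at its free ortho carbon by the allyl cation from 7 (H2SO4 on SiO2, CH2Cl2, rt) to give the (E)-1,3-diarylpropene F1. Dihydroxylation [K2OsO2(OH)4 cat., (DHQ)2PHAL, N-methylmorpholine N-oxide, acetone/H2O] should give the (1S,2S)-diol F2; a minor diastereomer would be separable because the catechin unit is homochiral. Intramolecular Mitsunobu etherification (PPh3, DIAD, THF) inverts the benzylic carbinol and gives the 2,3-trans alcohol F3. Dess–Martin oxidation gives the flavan-3-one F4, and LiBH(s-Bu)3 (THF, −78 °C) adds hydride anti to the 2-aryl group to give 10.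

Step 6 (etherification). Displacement by the ortho-hindered phenol may be slow, so that SN1 leakage erodes the inversion at the benzylic carbinol or elimination consumes 8. The fallback sets out from 4 and 8 and returns at 10; it changes the order of events. The unhindered phenol 4 is etherified with 8 under the same Mitsunobu conditions to give the aryl ether F5. The gold-catalysed closure then gives penta-O-benzyl-(−)-epigallocatechin F6. Electrophile 3 is finally condensed with an excess of F6 (TMSOTf, CH2Cl2, −78 °C), C8 of the flavan being the usual site of attack, to reach 10.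

Step 3 (arylation). The C4 cation may attack the carbon para to the hydroxyl of 4, α-facial selectivity may be incomplete, and the phenol may be alkylated twice. The fallback sets out from 3 and returns at 5; it removes the regiochemical question from the C–C bond formation. Threefold-symmetric phloroglucinol (commercial, in excess; BF3·OEt2, dioxane/CH2Cl2, 0 °C) is used as the nucleophile to give the triol F7. Its unhindered 5-hydroxyl and one of the two equivalent flanking hydroxyls are then benzylated (BnBr 2 equiv, K2CO3, DMF, 0 °C) to give 5; the second flanking hydroxyl should be shielded once its neighbour is etherified.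

Further compounds
F1 | step 7 | 3,5-bis(benzyloxy)-2-(penta-O-benzylcatechin-4α-yl)-6-{(E)-3-[3,4,5-tris(benzyloxy)phenyl]prop-2-en-1-yl}phenol | Oc1c(C/C=C/c2cc(OCc3ccccc3)c(OCc3ccccc3)c(OCc3ccccc3)c2)c(OCc2ccccc2)cc(OCc2ccccc2)c1[C@@H]1c2c(OCc3ccccc3)cc(OCc3ccccc3)cc2O[C@H](c2ccc(OCc3ccccc3)c(OCc3ccccc3)c2)[C@H]1OCc1ccccc1
F2 | step 7 | (1S,2S)-3-[2-hydroxy-4,6-bis(benzyloxy)-3-(penta-O-benzylcatechin-4α-yl)phenyl]-1-[3,4,5-tris(benzyloxy)phenyl]propane-1,2-diol | Oc1c(C[C@H](O)[C@@H](O)c2cc(OCc3ccccc3)c(OCc3ccccc3)c(OCc3ccccc3)c2)c(OCc2ccccc2)cc(OCc2ccccc2)c1[C@@H]1c2c(OCc3ccccc3)cc(OCc3ccccc3)cc2O[C@H](c2ccc(OCc3ccccc3)c(OCc3ccccc3)c2)[C@H]1OCc1ccccc1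
F3 | step 7 | penta-O-benzylcatechin-(4α→8)-5,7,3',4',5'-penta-O-benzyl-(+)-gallocatechin (lower unit 2R,3S, the C3 epimer of 10) | O[C@H]1Cc2c(OCc3ccccc3)cc(OCc3ccccc3)c([C@@H]3c4c(OCc5ccccc5)cc(OCc5ccccc5)cc4O[C@H](c4ccc(OCc5ccccc5)c(OCc5ccccc5)c4)[C@H]3OCc3ccccc3)c2O[C@@H]1c1cc(OCc2ccccc2)c(OCc2ccccc2)c(OCc2ccccc2)c1
F4 | step 7 | lower-unit flavan-3-one of F3 (2R) | O=C1Cc2c(OCc3ccccc3)cc(OCc3ccccc3)c([C@@H]3c4c(OCc5ccccc5)cc(OCc5ccccc5)cc4O[C@H](c4ccc(OCc5ccccc5)c(OCc5ccccc5)c4)[C@H]3OCc3ccccc3)c2O[C@@H]1c1cc(OCc2ccccc2)c(OCc2ccccc2)c(OCc2ccccc2)c1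
F5 | step 6 | 1,3-bis(benzyloxy)-5-{(R)-[(2R)-oxiran-2-yl][3,4,5-tris(benzyloxy)phenyl]methoxy}benzene | O(c1cc(OCc2ccccc2)cc(OCc2ccccc2)c1)[C@@H]([C@H]1CO1)c1cc(OCc2ccccc2)c(OCc2ccccc2)c(OCc2ccccc2)c1
F6 | step 6 | 5,7,3',4',5'-penta-O-benzyl-(−)-epigallocatechin (2R,3R) | O[C@@H]1Cc2c(OCc3ccccc3)cc(OCc3ccccc3)cc2O[C@@H]1c1cc(OCc2ccccc2)c(OCc2ccccc2)c(OCc2ccccc2)c1
F7 | step 3 | 2-(penta-O-benzylcatechin-4α-yl)benzene-1,3,5-triol | Oc1cc(O)c([C@@H]2c3c(OCc4ccccc4)cc(OCc4ccccc4)cc3O[C@H](c3ccc(OCc4ccccc4)c(OCc4ccccc4)c3)[C@H]2OCc2ccccc2)c(O)c1
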